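## Analysis of the target

Broussoflavonol E is a flavonol. Rings A and C form a chromen-4-one, ring B sits on C2, and ring D is a 2,2-dimethyldihydropyran fused to ring B through C3' (its CH2) and C4' (its oxygen). Ring A carries hydroxyls on C5 and C7 and a 2-methylbut-3-en-2-yl (1,1-dimethylallyl) group on C8. Ring C carries the 3-OH, and ring B a prenyl group on C2' and a hydroxyl on C5'. The molecule has no stereocentre, so every problem is one of regiochemistry and chemoselectivity.

The sensitive groups are two different C5 alkenes and four phenolic or enolic hydroxyls. Acid can close the 7-OH onto the C8 alkene, and late hydrogenation or strong Lewis acids are excluded. Two features make the synthesis hard: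

- The quaternary benzylic carbon on C8 is wedged between C7–OH and C8a–O1. Alkylation or Claisen chemistry on a phloroglucinol cannot tell C6 from C8.
- Ring B is pentasubstituted, with three neighbouring carbon substituents on C1', C2' and C3'.

The route rests on one feature of ring A. It is a 5,7-dioxygenated benzene fused to the pyranone at C4a–C8a. Its atoms C5 to C8 can therefore be written as a 1,3-dicarbonyl chain on a finished ring C: C5 as an ester carbon on C4a, and C8–C7–C6 as a substituted acetonyl chain on C8a. Ring A is then closed last by forming C5–C6.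

## Retrosynthetic reasoning

**22 to 21.** The 3-OH and the 5'-OH are carried as methoxymethyl ethers. These survive the amide-base steps and leave by acetal cleavage, so the last step needs neither hydrogen nor a Lewis acid.

**21 to 20 (C5–C6).** C5 is a carbonyl-level carbon bound to C4a, and C6 lies between two oxygenated carbons, which is the polarity of a Claisen condensation. Cutting here leaves ring C intact and turns ring A into an open chain in which every substituent has a fixed place. Forward, the acetyl methyl carbon of 20 must attack the ester and the ring must aromatise.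

**20 to 19 (C7–C8).** In 19 the CH2 on C8a is vinylogous to both the C4 carbonyl and the ester, so its anion can take up an acetyl group. The acetyl group is added only now, so that the open polyketone 18 has a single way to cyclise.

**19 to 18 (O1–C8a).** A 4-pyranone is the cyclodehydration product of a 1,3,5-tricarbonyl array. Whichever terminal oxygen closes the ring, the same pyranone results.

**18 to 7 and 17 (C2–C3).** The bond between the aroyl carbon and the oxygen-bearing C3 is cut. Ring B then enters as the simple acid 16, activated as 17, and the C3 oxygen is already present in 7. Forward, the α-alkoxy methylene of 7 must be acylated as a dianion.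

**7 to 4 and 6 (C4a–C8a).** C-Acylation of β-keto ester 4 by acid chloride 6, made from acid 5. The quaternary carbon of the C8 substituent is bought ready-made in 5, so no bond to it has to be formed on a crowded arene.

**4 to 2 and 3, and 2 to 1 (C4–C4a).** A crossed Claisen condensation of methyl acetate 3 with the protected glycolate 2, which comes from 1.

**16 to 15 to 14.** The acid comes from the aldehyde. The C2'–CH2 bond of the prenyl group is cut to the aryl bromide 14, whose bromine marks C2' from the start.

**14 to 13 to 12.** Ring D is traced to an aryl propargyl ether. Its thermal rearrangement forms the C3'–C bond and the pyran ring at the only free ortho position. The chromene alkene is hydrogenated before any other alkene is present.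

**12 to 11 to 9 and 10, and 9 to 8.** Two O-alkylations of a catechol, ordered by acidity: the hydroxyl para to the formyl group takes the propargyl unit 10, the other the MOM group. The catechol 9 comes from commercial 6-bromovanillin 8 by demethylation.

## Alternatives that were turned down

**Alternative 1:** The disconnection cuts both trisubstituted C=C bonds of the C5 units on C2' and C3' of ring B. Both CH2–CHO arms are traced to the CH2–CH=CH–CH2 bridge of a 5,8-dihydronaphthalene. Forward, ozonolysis and a twofold Wittig isopropylidenation would give 4-(tert-butyldimethylsilyloxy)-5-(methoxymethoxy)-2,3-bis(3-methylbut-2-enyl)phenyl trifluoromethanesulfonate A1.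
- For: the two neighbouring carbon substituents come from one fused ring, so their positions are beyond doubt and no coupling at a hindered position is needed. On the regiochemistry of ring B this is as strong as, or stronger than, the chosen route, which depends on a selective catechol alkylation and on a prenyl cross-coupling.
- Against: two enolisable arylacetaldehydes must survive a basic ylide together, and an electron-rich arene must survive ozone. The later acid closure of ring D has to proceed next to a second prenyl group that can take part in cation–olefin cyclisation. Ring A, the harder half, is not addressed.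
- In exchange, the chosen strategy closes ring D before any prenyl group exists and fixes every position of ring A.

**Alternative 2:** The disconnection cuts the two C–C bonds from the quaternary carbon of the C8 substituent to its methyl and vinyl groups. Forward, a methyl Grignard reagent adds to an ortho-Boc-oxy aryl methyl ketone, Boc transfer and elimination give an o-quinone methide, and a vinyl Grignard reagent adds to its exocyclic carbon. The product would be methyl 2,4-dihydroxy-6-(methoxymethoxy)-3-(2-methylbut-3-en-2-yl)benzoate A2.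
- For: the position of the quaternary carbon is fixed by the acetyl group, and the sequence is short. For ring A alone it is probably as short as the chosen route.
- Against: the quaternary centre forms by addition to a fully substituted exocyclic carbon between two ortho oxygens. An o-quinone methide with methyl groups on that carbon can escape by a 1,5-hydrogen shift to the isopropenyl phenol. The ester on the same ring competes for the Grignard reagents. Ring C must still be closed afterwards from a hindered benzoate, with extra protecting-group steps to tell the ring A hydroxyls apart.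
- In exchange, the chosen strategy forms no bond to the quaternary carbon on the arene and has ring C closed before ring A exists.

**Alternative 3:** The disconnection cuts C1'–C2' and C5'–C6' of ring B. Forward, a Diels–Alder addition of a ring D-fused 3-alkoxyfuran to a 2-ethynylchromone, with opening of the oxygen bridge, would give 2-[8-hydroxy-2,2-dimethyl-5-(3-methylbut-2-enyl)chroman-6-yl]-3,5,7-tris(methoxymethoxy)-8-(2-methylbut-3-en-2-yl)chromen-4-one A3.
- For: it is the most convergent plan. Ring B and its bond to C2 form together, the 5'-phenol appears where needed, and the donor oxygen should steer both the orientation of the addition and the bridge opening. In convergence it is stronger than the chosen route.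
- Against: the ethynylchromone must already hold the complete ring A with its C8 substituent, so the main problem is only passed on. The fused, prenylated alkoxyfuran is an acid-sensitive heterocycle that needs its own multistep synthesis. A tetrasubstituted furan and a hindered ynone should react slowly, with conjugate addition as a competing path.
- In exchange, the chosen strategy builds ring B with ordinary ionic and cross-coupling chemistry and gives a single answer to the ring A problem.

Key step: step 14

Remark on the chemistry: 7 and 18 are enolised polycarbonyl compounds drawn in their keto forms. 20 is used as the racemate, because its single stereocentre (C8) becomes an aromatic carbon in step 14.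

## Route

Step 1
Reactants: 1 methyl 2-hydroxyacetate
Product: 2 methyl 2-(methoxymethoxy)acetate
Conditions: MOMCl, i-Pr2NEt, CH2Cl2, 0 °C to rt
Reagents that add atoms: chloromethyl methyl ether, COCCl
Why: O-Alkylation of the primary alcohol by the α-chloro ether under amine base (acetal formation); the ester is not touched.

Step 2
Reactants: 2 methyl 2-(methoxymethoxy)acetate; 3 methyl acetate
Product: 4 methyl 4-(methoxymethoxy)-3-oxobutanoate
Conditions: 3 (2.2 equiv), LiN(i-Pr)2 (2.2 equiv), THF, −78 °C; then 2, −78 to −30 °C; AcOH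
Reagents that add atoms: none
Why: Crossed Claisen condensation: the lithium enolate of 3 adds to the more electrophilic α-alkoxy ester 2. The second equivalent of enolate deprotonates the β-keto ester formed, which drives the reaction and stops further addition.

Step 3
Reactants: 4 methyl 4-(methoxymethoxy)-3-oxobutanoate; 5 3,3-dimethylpent-4-enoic acid
Product: 7 methyl 2-[2-(methoxymethoxy)acetyl]-5,5-dimethyl-3-oxohept-6-enoate, via 3,3-dimethylpent-4-enoyl chloride 6 (not isolated)
Conditions: 5, (COCl)2, DMF (cat.), CH2Cl2, rt, evaporate; then 4, MgCl2, pyridine, CH2Cl2, 0 °C to rt; aq. citric acid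
Reagents that add atoms: none
Why: Acid chloride formation, then C-acylation of the magnesium chelate of the β-keto ester (soft enolisation), which gives the 2-acyl β-keto ester and not the enol ester.

Step 4
Reactants: 8 2-bromo-4-hydroxy-5-methoxybenzaldehyde (6-bromovanillin)
Product: 9 2-bromo-4,5-dihydroxybenzaldehyde
Conditions: AlCl3, pyridine, CH2Cl2, reflux; then aq. HCl
Reagents that add atoms: none
Why: Lewis acid-mediated ether cleavage: AlCl3 chelates the ortho-hydroxy-methoxy unit and pyridine removes the methyl group by SN2 attack. Aryl bromide and aldehyde are inert.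

Step 5
Reactants: 9 2-bromo-4,5-dihydroxybenzaldehyde; 10 3-chloro-3-methylbut-1-yne
Product: 11 2-bromo-5-hydroxy-4-(2-methylbut-3-yn-2-yloxy)benzaldehyde
Conditions: 10 (1.3 equiv), K2CO3 (1.0 equiv), KI (cat.), CuI (cat.), DMF, 50 °C
Reagents that add atoms: none
Why: Copper-assisted O-alkylation by the tertiary propargylic chloride. The hydroxyl para to the formyl group is the more acidic, so with one equivalent of base only this one is ionised and alkylated, and a second bulky ether next to the first is disfavoured.

Step 6
Reactants: 11 2-bromo-5-hydroxy-4-(2-methylbut-3-yn-2-yloxy)benzaldehyde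
Product: 12 2-bromo-5-(methoxymethoxy)-4-(2-methylbut-3-yn-2-yloxy)benzaldehyde
Conditions: MOMCl, i-Pr2NEt, CH2Cl2, 0 °C to rt
Reagents that add atoms: chloromethyl methyl ether, COCCl
Why: Standard O-alkylation of the remaining phenol to its MOM acetal; no other nucleophilic site is present.

Step 7
Reactants: 12 2-bromo-5-(methoxymethoxy)-4-(2-methylbut-3-yn-2-yloxy)benzaldehyde
Product: 13 5-bromo-8-(methoxymethoxy)-2,2-dimethyl-2H-chromene-6-carbaldehyde
Conditions: N,N-diethylaniline, 190 °C
Reagents that add atoms: none
Why: Aromatic propargyl Claisen rearrangement to the only free ortho carbon, then 1,5-hydrogen shift and oxa-6π electrocyclisation to the 2H-chromene. The other ortho carbon bears the MOM-oxy group and cannot rearomatise, so the regiochemistry is fixed.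

Step 8
Reactants: 13 5-bromo-8-(methoxymethoxy)-2,2-dimethyl-2H-chromene-6-carbaldehyde
Product: 14 5-bromo-8-(methoxymethoxy)-2,2-dimethylchroman-6-carbaldehyde
Conditions: H2 (3 atm), RhCl(PPh3)3 (5 mol%), benzene–EtOH, rt
Reagents that add atoms: none
Why: Homogeneous hydrogenation of the cis-disubstituted styrene-type alkene. RhCl(PPh3)3 should neither cleave the aryl bromide nor reduce the aldehyde at room temperature, and the alkene is removed here because all later alkenes must stay.

Step 9
Reactants: 14 5-bromo-8-(methoxymethoxy)-2,2-dimethylchroman-6-carbaldehyde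
Product: 15 8-(methoxymethoxy)-2,2-dimethyl-5-(3-methylbut-2-enyl)chroman-6-carbaldehyde
Conditions: tributyl(3-methylbut-2-enyl)stannane, Pd(PPh3)4 (5 mol%), DMF, 100 °C
Reagents that add atoms: tributyl(3-methylbut-2-enyl)stannane, CC(C)=CC[Sn](CCCC)(CCCC)CCCC
Why: Stille coupling: the ortho-formyl group helps oxidative addition, and reductive elimination at the less substituted allyl terminus should give the linear prenyl arene. The aldehyde is tolerated.

Step 10
Reactants: 15 8-(methoxymethoxy)-2,2-dimethyl-5-(3-methylbut-2-enyl)chroman-6-carbaldehyde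
Product: 16 8-(methoxymethoxy)-2,2-dimethyl-5-(3-methylbut-2-enyl)chroman-6-carboxylic acid
Conditions: NaClO2, NaH2PO4, 2-methylbut-2-ene (excess), t-BuOH–H2O, rt
Reagents that add atoms: sodium chlorite, [Na+].[O-]Cl=O
Why: Pinnick oxidation: buffered chlorite oxidises only the aldehyde, and the excess alkene scavenger takes up the hypochlorous acid so that the prenyl group and the MOM ether remain.

Step 11
Reactants: 7 methyl 2-[2-(methoxymethoxy)acetyl]-5,5-dimethyl-3-oxohept-6-enoate; 16 8-(methoxymethoxy)-2,2-dimethyl-5-(3-methylbut-2-enyl)chroman-6-carboxylic acid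
Product: 18 methyl 2-{2-(methoxymethoxy)-3-[8-(methoxymethoxy)-2,2-dimethyl-5-(3-methylbut-2-enyl)chroman-6-yl]-3-oxopropanoyl}-5,5-dimethyl-3-oxohept-6-enoate, via chroman-6-carbonyl chloride 17 (not isolated)
Conditions: 16, 1-chloro-N,N,2-trimethylprop-1-en-1-amine, CH2Cl2, rt; 7, LiN(i-Pr)2 (3.2 equiv), THF, −78 to −40 °C; then 17, −78 to −20 °C; AcOH
Reagents that add atoms: none
Why: Neutral acid chloride formation, then γ-acylation of a β-dicarbonyl dianion. The base removes first the central methine proton and then a proton of the α-alkoxy methylene (the other methylene is neopentyl-type and shielded), and the more basic terminal carbon is aroylated. The third equivalent of base takes up the acidic product.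

Step 12
Reactants: 18 methyl 2-{2-(methoxymethoxy)-3-[8-(methoxymethoxy)-2,2-dimethyl-5-(3-methylbut-2-enyl)chroman-6-yl]-3-oxopropanoyl}-5,5-dimethyl-3-oxohept-6-enoate
Product: 19 methyl 6-(2,2-dimethylbut-3-enyl)-3-(methoxymethoxy)-2-[8-(methoxymethoxy)-2,2-dimethyl-5-(3-methylbut-2-enyl)chroman-6-yl]-4-oxo-4H-pyran-5-carboxylate
Conditions: PPh3, CCl4, Et3N, MeCN, rt
Reagents that add atoms: none
Why: Cyclodehydration of the 1,3,5-tricarbonyl array to the 4-pyranone under Appel-type activation: one terminal enol oxygen becomes an oxyphosphonium leaving group and is displaced by the other, and either oxygen gives the same ring. Et3N takes up the HCl, so both MOM ethers should survive.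

Step 13
Reactants: 19 methyl 6-(2,2-dimethylbut-3-enyl)-3-(methoxymethoxy)-2-[8-(methoxymethoxy)-2,2-dimethyl-5-(3-methylbut-2-enyl)chroman-6-yl]-4-oxo-4H-pyran-5-carboxylate
Product: 20 methyl 6-(4,4-dimethyl-2-oxohex-5-en-3-yl)-3-(methoxymethoxy)-2-[8-(methoxymethoxy)-2,2-dimethyl-5-(3-methylbut-2-enyl)chroman-6-yl]-4-oxo-4H-pyran-5-carboxylate (racemic)
Conditions: LiN(SiMe3)2 (2.2 equiv), THF, −78 °C; 1-acetylbenzotriazole, −78 to −20 °C; AcOH
Reagents that add atoms: 1-acetyl-1H-benzotriazole, CC(=O)n1nnc2ccccc12
Why: Vinylogous deprotonation of the CH2 on C8a gives an extended enolate that is C-acylated at its exocyclic carbon, as known for 2-alkyl-4-pyranones. The second equivalent of base takes up the more acidic product and protects it from further reaction. The new stereocentre forms as a racemate and is lost in step 14.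

Step 14
Reactants: 20 methyl 6-(4,4-dimethyl-2-oxohex-5-en-3-yl)-3-(methoxymethoxy)-2-[8-(methoxymethoxy)-2,2-dimethyl-5-(3-methylbut-2-enyl)chroman-6-yl]-4-oxo-4H-pyran-5-carboxylate (racemic)
Product: 21 5,7-dihydroxy-3-(methoxymethoxy)-2-[8-(methoxymethoxy)-2,2-dimethyl-5-(3-methylbut-2-enyl)chroman-6-yl]-8-(2-methylbut-3-en-2-yl)chromen-4-one
Conditions: LiN(i-Pr)2 (3.2 equiv), THF, −78 to 0 °C; AcOH
Reagents that add atoms: none
Why: The base first removes the doubly activated C8–H (between the acetyl group and the vinylogous C8a) and then a proton of the acetyl methyl group, as in the dianion chemistry of β-diketones. The terminal enolate carbon (C6) adds to the ester carbonyl (C5) on the neighbouring ring carbon C4a, methoxide leaves, and the ring-closed diketo form tautomerises at once to the aromatic 5,7-diol, held as its dilithium salt until work-up. The closest known reaction type is the base-mediated Dieckmann closure of ortho-acetonyl benzoates to naphthalene-1,3-diols, together with the related biomimetic polyketide cyclisations. Ring A closes in a 6-(enolendo)-exo-trig mode, which Baldwin's rules favour. No stereocentre is formed, and the one at C8 of 20 disappears on enolisation. The step needs C-acylation by the terminal carbon and not O-acylation by the enolate oxygen, which would give a fused pyranopyranone lactone. The dianion reacts at its most basic carbon terminus, the bulky tertiary alkyl group on C8 should turn towards O1 and so hold the acetyl group beside the ester, and aromatisation makes the C-acylation irreversible. Because the chain fixes every ring A substituent, no 6-alkyl isomer can form.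

Step 15
Reactants: 21 5,7-dihydroxy-3-(methoxymethoxy)-2-[8-(methoxymethoxy)-2,2-dimethyl-5-(3-methylbut-2-enyl)chroman-6-yl]-8-(2-methylbut-3-en-2-yl)chromen-4-one
Product: 22 Broussoflavonol E, 3,5,7-trihydroxy-2-[8-hydroxy-2,2-dimethyl-5-(3-methylbut-2-enyl)chroman-6-yl]-8-(2-methylbut-3-en-2-yl)chromen-4-one
Conditions: HCl (2 M aq.), MeOH–THF, 40 °C
Reagents that add atoms: none
Why: Acid-catalysed acetal exchange with methanol frees the enolic 3-OH and the 5'-phenol. Dilute acid at moderate temperature is chosen so that the C8 alkene beside the 7-OH and the prenyl group should not be protonated.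

## Compound list

1 | methyl 2-hydroxyacetate | COC(=O)CO | starting material
2 | methyl 2-(methoxymethoxy)acetate | COCOCC(=O)OC | intermediate
3 | methyl acetate | CC(=O)OC | starting material
4 | methyl 4-(methoxymethoxy)-3-oxobutanoate | COCOCC(=O)CC(=O)OC | intermediate
5 | 3,3-dimethylpent-4-enoic acid | C=CC(C)(C)CC(=O)O | starting material
6 | 3,3-dimethylpent-4-enoyl chloride | C=CC(C)(C)CC(=O)Cl | intermediate
7 | methyl 2-[2-(methoxymethoxy)acetyl]-5,5-dimethyl-3-oxohept-6-enoate (keto form of a tautomeric mixture) | COCOCC(=O)C(C(=O)OC)C(=O)CC(C)(C)C=C | intermediate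
8 | 2-bromo-4-hydroxy-5-methoxybenzaldehyde (6-bromovanillin) | O=Cc1cc(OC)c(O)cc1Br | starting material
9 | 2-bromo-4,5-dihydroxybenzaldehyde | O=Cc1cc(O)c(O)cc1Br | intermediate
10 | 3-chloro-3-methylbut-1-yne | C#CC(C)(C)Cl | starting material
11 | 2-bromo-5-hydroxy-4-(2-methylbut-3-yn-2-yloxy)benzaldehyde | O=Cc1cc(O)c(OC(C)(C)C#C)cc1Br | intermediate
12 | 2-bromo-5-(methoxymethoxy)-4-(2-methylbut-3-yn-2-yloxy)benzaldehyde | O=Cc1cc(OCOC)c(OC(C)(C)C#C)cc1Br | intermediate
13 | 5-bromo-8-(methoxymethoxy)-2,2-dimethyl-2H-chromene-6-carbaldehyde | O=Cc1cc(OCOC)c2OC(C)(C)C=Cc2c1Br | intermediate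
14 | 5-bromo-8-(methoxymethoxy)-2,2-dimethylchroman-6-carbaldehyde | O=Cc1cc(OCOC)c2OC(C)(C)CCc2c1Br | intermediate
15 | 8-(methoxymethoxy)-2,2-dimethyl-5-(3-methylbut-2-enyl)chroman-6-carbaldehyde | O=Cc1cc(OCOC)c2OC(C)(C)CCc2c1CC=C(C)C | intermediate
16 | 8-(methoxymethoxy)-2,2-dimethyl-5-(3-methylbut-2-enyl)chroman-6-carboxylic acid | OC(=O)c1cc(OCOC)c2OC(C)(C)CCc2c1CC=C(C)C | intermediate
17 | 8-(methoxymethoxy)-2,2-dimethyl-5-(3-methylbut-2-enyl)chroman-6-carbonyl chloride | ClC(=O)c1cc(OCOC)c2OC(C)(C)CCc2c1CC=C(C)C | intermediate
18 | methyl 2-{2-(methoxymethoxy)-3-[8-(methoxymethoxy)-2,2-dimethyl-5-(3-methylbut-2-enyl)chroman-6-yl]-3-oxopropanoyl}-5,5-dimethyl-3-oxohept-6-enoate (keto form of a tautomeric mixture) | COC(=O)C(C(=O)CC(C)(C)C=C)C(=O)C(OCOC)C(=O)c1cc(OCOC)c2OC(C)(C)CCc2c1CC=C(C)C | intermediate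
19 | methyl 6-(2,2-dimethylbut-3-enyl)-3-(methoxymethoxy)-2-[8-(methoxymethoxy)-2,2-dimethyl-5-(3-methylbut-2-enyl)chroman-6-yl]-4-oxo-4H-pyran-5-carboxylate | COC(=O)c1c(CC(C)(C)C=C)oc(-c2cc(OCOC)c3OC(C)(C)CCc3c2CC=C(C)C)c(OCOC)c1=O | intermediate
20 | methyl 6-(4,4-dimethyl-2-oxohex-5-en-3-yl)-3-(methoxymethoxy)-2-[8-(methoxymethoxy)-2,2-dimethyl-5-(3-methylbut-2-enyl)chroman-6-yl]-4-oxo-4H-pyran-5-carboxylate (racemic) | COC(=O)c1c(C(C(C)=O)C(C)(C)C=C)oc(-c2cc(OCOC)c3OC(C)(C)CCc3c2CC=C(C)C)c(OCOC)c1=O | intermediate
21 | 5,7-dihydroxy-3-(methoxymethoxy)-2-[8-(methoxymethoxy)-2,2-dimethyl-5-(3-methylbut-2-enyl)chroman-6-yl]-8-(2-methylbut-3-en-2-yl)chromen-4-one | C=CC(C)(C)c1c(O)cc(O)c2c(=O)c(OCOC)c(-c3cc(OCOC)c4OC(C)(C)CCc4c3CC=C(C)C)oc12 | intermediate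
22 | Broussoflavonol E, 3,5,7-trihydroxy-2-[8-hydroxy-2,2-dimethyl-5-(3-methylbut-2-enyl)chroman-6-yl]-8-(2-methylbut-3-en-2-yl)chromen-4-one | C=CC(C)(C)c1c(O)cc(O)c2c(=O)c(O)c(-c3cc(O)c4c(c3CC=C(C)C)CCC(C)(C)O4)oc12 | target

## Step count and risks

Total step count: 15. Longest linear sequence: 12 steps (8 to 22, steps 4 to 15). The second branch (1 to 7, steps 1 to 3) joins at step 11.

**Step 14 (key step).** The ring closure may take the wrong course. The enolate oxygen may acylate instead of the terminal carbon (lactonisation to a pyranopyranone), or the second deprotonation may stay incomplete because the first anion is strongly delocalised.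
Fallback, from 19 back to 21: the anion of 19 (as in step 13) is C-acylated with prop-2-enyl 3-chloro-3-oxopropanoate. This gives methyl 6-[5,5-dimethyl-1,3-dioxo-1-(prop-2-enyloxy)hept-6-en-4-yl]-3-(methoxymethoxy)-2-[8-(methoxymethoxy)-2,2-dimethyl-5-(3-methylbut-2-enyl)chroman-6-yl]-4-oxo-4H-pyran-5-carboxylate F1. Its C6 methylene is doubly activated, so a mild base (DBU, THF) is enough for a thermodynamic Dieckmann closure onto the C5 ester. The product is prop-2-enyl 5,7-dihydroxy-3-(methoxymethoxy)-2-[8-(methoxymethoxy)-2,2-dimethyl-5-(3-methylbut-2-enyl)chroman-6-yl]-8-(2-methylbut-3-en-2-yl)-4-oxo-4H-chromene-6-carboxylate F2. Pd(PPh3)4 and morpholine remove the allyl group to give the corresponding chromene-6-carboxylic acid F3. As a 2,4,6-trioxygenated benzoic acid it should lose carbon dioxide on gentle warming and give 21.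

**Step 11.** Deprotonation at the wrong methylene, or O-acylation and double acylation of the polyanion, would give mixtures.
Fallback, from 4 and 17 back to 18: the dianion of 4 (NaH, then n-BuLi, THF) has only one γ-position. Its acylation with 17 gives methyl 4-(methoxymethoxy)-5-[8-(methoxymethoxy)-2,2-dimethyl-5-(3-methylbut-2-enyl)chroman-6-yl]-3,5-dioxopentanoate F4. Magnesium-mediated C-acylation of F4 at C2 with 6 (MgCl2, pyridine) then gives 18.

**Step 12.** The enol may close onto the methyl ester (lactonisation to a 4-hydroxy-2-pyranone) instead of onto the ketone, or a MOM ether may be lost to adventitious acid.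
Fallback, from 18 back to 19: cyclodehydration in strong acid (CF3CO2H, wet CH2Cl2) favours attack on the protonated ketone and removes both MOM groups on purpose. The product is methyl 6-(2,2-dimethylbut-3-enyl)-3-hydroxy-2-[8-hydroxy-2,2-dimethyl-5-(3-methylbut-2-enyl)chroman-6-yl]-4-oxo-4H-pyran-5-carboxylate F5. No phenol stands next to an alkene at this stage. Re-protection (MOMCl, i-Pr2NEt) gives 19.

**Step 13.** The hindered, neopentyl-type carbanion may be acylated on the C4 oxygen, or may fail to form the C–C bond.
Fallback, from 19 back to 20: the same anion adds to acetaldehyde, a small electrophile with no O/C ambiguity. The aldol product is methyl 6-(2-hydroxy-4,4-dimethylhex-5-en-3-yl)-3-(methoxymethoxy)-2-[8-(methoxymethoxy)-2,2-dimethyl-5-(3-methylbut-2-enyl)chroman-6-yl]-4-oxo-4H-pyran-5-carboxylate F6, as a mixture of diastereomers. Oxidation with Dess–Martin periodinane gives 20.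

**Step 9.** Coupling at the substituted terminus of the prenyl unit would give the 1,1-dimethylallyl isomer, and allyl transfer to the aldehyde may compete.
Fallback, from 14 back to 15: Stille coupling with allyltributylstannane, which has no such regiochemical question, gives 8-(methoxymethoxy)-2,2-dimethyl-5-(prop-2-enyl)chroman-6-carbaldehyde F7. Cross-metathesis with 2-methylbut-2-ene (second-generation Grubbs catalyst) gives 15.

**Step 15.** Protonation of the C8 alkene with ring closure by the 7-OH (dihydrofuran formation), or hydration of the prenyl group, may accompany acetal cleavage.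
Fallback, from 19 back to 22: the MOM groups are exchanged for silyl ethers before ring A exists. Acid methanolysis of 19 gives the diol pyranone methyl 6-(2,2-dimethylbut-3-enyl)-3-hydroxy-2-[8-hydroxy-2,2-dimethyl-5-(3-methylbut-2-enyl)chroman-6-yl]-4-oxo-4H-pyran-5-carboxylate F5. Silylation (TBSCl, imidazole, DMF) gives methyl 3-(tert-butyldimethylsilyloxy)-2-[8-(tert-butyldimethylsilyloxy)-2,2-dimethyl-5-(3-methylbut-2-enyl)chroman-6-yl]-6-(2,2-dimethylbut-3-enyl)-4-oxo-4H-pyran-5-carboxylate F8. Acetylation as in step 13 gives methyl 3-(tert-butyldimethylsilyloxy)-2-[8-(tert-butyldimethylsilyloxy)-2,2-dimethyl-5-(3-methylbut-2-enyl)chroman-6-yl]-6-(4,4-dimethyl-2-oxohex-5-en-3-yl)-4-oxo-4H-pyran-5-carboxylate F9. Ring closure as in step 14 gives 3-(tert-butyldimethylsilyloxy)-2-[8-(tert-butyldimethylsilyloxy)-2,2-dimethyl-5-(3-methylbut-2-enyl)chroman-6-yl]-5,7-dihydroxy-8-(2-methylbut-3-en-2-yl)chromen-4-one F10. Fluoride (Bu4NF, AcOH, THF, 0 °C) then frees 22 without any acid.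

## Further compounds

F1 | step 14 | methyl 6-[5,5-dimethyl-1,3-dioxo-1-(prop-2-enyloxy)hept-6-en-4-yl]-3-(methoxymethoxy)-2-[8-(methoxymethoxy)-2,2-dimethyl-5-(3-methylbut-2-enyl)chroman-6-yl]-4-oxo-4H-pyran-5-carboxylate (racemic) | C=CCOC(=O)CC(=O)C(C(C)(C)C=C)c1oc(-c2cc(OCOC)c3OC(C)(C)CCc3c2CC=C(C)C)c(OCOC)c(=O)c1C(=O)OC
F2 | step 14 | prop-2-enyl 5,7-dihydroxy-3-(methoxymethoxy)-2-[8-(methoxymethoxy)-2,2-dimethyl-5-(3-methylbut-2-enyl)chroman-6-yl]-8-(2-methylbut-3-en-2-yl)-4-oxo-4H-chromene-6-carboxylate | C=CCOC(=O)c1c(O)c(C(C)(C)C=C)c2oc(-c3cc(OCOC)c4OC(C)(C)CCc4c3CC=C(C)C)c(OCOC)c(=O)c2c1O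
F3 | step 14 | 5,7-dihydroxy-3-(methoxymethoxy)-2-[8-(methoxymethoxy)-2,2-dimethyl-5-(3-methylbut-2-enyl)chroman-6-yl]-8-(2-methylbut-3-en-2-yl)-4-oxo-4H-chromene-6-carboxylic acid | OC(=O)c1c(O)c(C(C)(C)C=C)c2oc(-c3cc(OCOC)c4OC(C)(C)CCc4c3CC=C(C)C)c(OCOC)c(=O)c2c1O
F4 | step 11 | methyl 4-(methoxymethoxy)-5-[8-(methoxymethoxy)-2,2-dimethyl-5-(3-methylbut-2-enyl)chroman-6-yl]-3,5-dioxopentanoate | COC(=O)CC(=O)C(OCOC)C(=O)c1cc(OCOC)c2OC(C)(C)CCc2c1CC=C(C)C
F5 | step 12 | methyl 6-(2,2-dimethylbut-3-enyl)-3-hydroxy-2-[8-hydroxy-2,2-dimethyl-5-(3-methylbut-2-enyl)chroman-6-yl]-4-oxo-4H-pyran-5-carboxylate | COC(=O)c1c(CC(C)(C)C=C)oc(-c2cc(O)c3OC(C)(C)CCc3c2CC=C(C)C)c(O)c1=O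
F6 | step 13 | methyl 6-(2-hydroxy-4,4-dimethylhex-5-en-3-yl)-3-(methoxymethoxy)-2-[8-(methoxymethoxy)-2,2-dimethyl-5-(3-methylbut-2-enyl)chroman-6-yl]-4-oxo-4H-pyran-5-carboxylate (mixture of diastereomers) | COC(=O)c1c(C(C(C)O)C(C)(C)C=C)oc(-c2cc(OCOC)c3OC(C)(C)CCc3c2CC=C(C)C)c(OCOC)c1=O
F7 | step 9 | 8-(methoxymethoxy)-2,2-dimethyl-5-(prop-2-enyl)chroman-6-carbaldehyde | O=Cc1cc(OCOC)c2OC(C)(C)CCc2c1CC=C
F8 | step 15 | methyl 3-(tert-butyldimethylsilyloxy)-2-[8-(tert-butyldimethylsilyloxy)-2,2-dimethyl-5-(3-methylbut-2-enyl)chroman-6-yl]-6-(2,2-dimethylbut-3-enyl)-4-oxo-4H-pyran-5-carboxylate | COC(=O)c1c(CC(C)(C)C=C)oc(-c2cc(O[Si](C)(C)C(C)(C)C)c3OC(C)(C)CCc3c2CC=C(C)C)c(O[Si](C)(C)C(C)(C)C)c1=O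
F9 | step 15 | methyl 3-(tert-butyldimethylsilyloxy)-2-[8-(tert-butyldimethylsilyloxy)-2,2-dimethyl-5-(3-methylbut-2-enyl)chroman-6-yl]-6-(4,4-dimethyl-2-oxohex-5-en-3-yl)-4-oxo-4H-pyran-5-carboxylate (racemic) | COC(=O)c1c(C(C(C)=O)C(C)(C)C=C)oc(-c2cc(O[Si](C)(C)C(C)(C)C)c3OC(C)(C)CCc3c2CC=C(C)C)c(O[Si](C)(C)C(C)(C)C)c1=O
F10 | step 15 | 3-(tert-butyldimethylsilyloxy)-2-[8-(tert-butyldimethylsilyloxy)-2,2-dimethyl-5-(3-methylbut-2-enyl)chroman-6-yl]-5,7-dihydroxy-8-(2-methylbut-3-en-2-yl)chromen-4-one | C=CC(C)(C)c1c(O)cc(O)c2c(=O)c(O[Si](C)(C)C(C)(C)C)c(-c3cc(O[Si](C)(C)C(C)(C)C)c4OC(C)(C)CCc4c3CC=C(C)C)oc12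
A1 | alternative 1 | 4-(tert-butyldimethylsilyloxy)-5-(methoxymethoxy)-2,3-bis(3-methylbut-2-enyl)phenyl trifluoromethanesulfonate | CC(C)=CCc1c(OS(=O)(=O)C(F)(F)F)cc(OCOC)c(O[Si](C)(C)C(C)(C)C)c1CC=C(C)C
A2 | alternative 2 | methyl 2,4-dihydroxy-6-(methoxymethoxy)-3-(2-methylbut-3-en-2-yl)benzoate | COC(=O)c1c(O)c(C(C)(C)C=C)c(O)cc1OCOC
A3 | alternative 3 | 2-[8-hydroxy-2,2-dimethyl-5-(3-methylbut-2-enyl)chroman-6-yl]-3,5,7-tris(methoxymethoxy)-8-(2-methylbut-3-en-2-yl)chromen-4-one | C=CC(C)(C)c1c(OCOC)cc(OCOC)c2c(=O)c(OCOC)c(-c3cc(O)c4OC(C)(C)CCc4c3CC=C(C)C)oc12
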